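**Plan**

1. Retrosynthetic cuts: the two acetates; C13–O/C14–O back to a 13E allylic alcohol; C13=C14 (olefination of the C13 methyl ketone on the bicyclic core with a two-carbon phosphonoacetate); C4–C5 (lactone-enolate [3,3] shift, which also creates the 1(10) olefin); C1–C10; C9–C11; C8–CH3.
2. Forward order: ring B comes from 2-methylcyclohexenone (conjugate methylation, then Mukaiyama–Michael addition to methyl vinyl ketone); a C1–C4 arm is attached at C10 and ring A is closed by an Ireland–Claisen rearrangement of a δ-lactone; the side chain is finished last.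
3. Enabling feature: C13 is a tertiary carbinol carrying the C16 methyl next to the oxygenated C14–C15 unit, i.e. a 2-methyl-1,2,3-triol with an anti C13/C14 relationship. This is the hydration pattern of a 13E trisubstituted allylic alcohol, so the C13–C14 bond is made as a C=C bond from the C13 methyl ketone of the ring A/ring B core, and both stereocentres are read off its geometry.
4. Stereochemistry: C8 from the chiral copper catalyst; C9 from C8 (addition anti to the C8 methyl); C1 from CBS reduction, relayed suprafacially to C5 and C4 in the boat Claisen; C13 and C14 from Sharpless epoxidation (L-(+)-tartrate) of the 13E olefin and inversion at C13 on hydrolysis.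

Key step: step 11

Remark: halimane numbering is used (ring A = C1–C5 and C10, ring B = C5–C10, side chain C11–C16 on C9, ester carbon C18). In the target, H-5 and the methyls on C4, C8 and C9 lie on one face; CO2Me and the side chain lie on the other.

**Route**

Step 1
Reactants: 1 2-methylcyclohex-2-en-1-one
Product: 3 (R)-[(2,3-dimethylcyclohex-1-en-1-yl)oxy]trimethylsilane, via dimethylaluminium enolate 2 (not isolated)
Conditions: Me3Al, copper thiophene-2-carboxylate (cat.), BINOL-derived bis(1-phenylethyl)amine phosphoramidite (cat., enantiomer that gives 3R), Et2O, −30 °C; then TMSOTf, −30 → 0 °C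
Reagents that add atoms: trimethylaluminium, C[Al](C)C; trimethylsilyl trifluoromethanesulfonate, C[Si](C)(C)OS(=O)(=O)C(F)(F)F
Why: Copper-catalysed asymmetric conjugate addition of Me3Al to the 2-substituted enone, in which the chiral phosphoramidite–copper complex selects the enone face and so sets C8 (R), followed by O-silylation of the aluminium enolate, which fixes the tetrasubstituted enol ether.

Step 2
Reactants: 3 (R)-[(2,3-dimethylcyclohex-1-en-1-yl)oxy]trimethylsilane; 4 methyl vinyl ketone
Product: 5 (2S,3R)-2,3-dimethyl-2-(3-oxobutyl)cyclohexan-1-one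
Conditions: BF3·OEt2, i-PrOH, CH2Cl2, −78 °C
Reagents that add atoms: none
Why: Mukaiyama–Michael addition in which the silyl enol ether attacks the BF3-activated enone at C9 from the face anti to the pseudoaxial C8 methyl (axial attack), which should give the quaternary C9 centre with the two methyls cis, while the alcohol takes up the silyl group and releases the 1,5-diketone without aldol closure.

Step 3
Reactants: 5 (2S,3R)-2,3-dimethyl-2-(3-oxobutyl)cyclohexan-1-one
Product: 6 (2S,3R)-2,3-dimethyl-2-[2-(2-methyl-1,3-dioxolan-2-yl)ethyl]cyclohexan-1-one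
Conditions: TMSOCH2CH2OTMS, TMSOTf (cat.), CH2Cl2, −78 °C
Reagents that add atoms: 1,2-bis(trimethylsilyloxy)ethane, C[Si](C)(C)OCCO[Si](C)(C)C
Why: Noyori ketalisation should be much faster at the unhindered methyl ketone than at the ring ketone flanked by quaternary C9, so only the side-chain carbonyl is masked for the organolithium and enolate steps that follow.

Step 4
Reactants: 6 (2S,3R)-2,3-dimethyl-2-[2-(2-methyl-1,3-dioxolan-2-yl)ethyl]cyclohexan-1-one
Product: 7 (E)-2,4,6-triisopropylbenzenesulfonyl hydrazone of ketone 6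
Conditions: 2,4,6-(i-Pr)3C6H2SO2NHNH2, THF, rt
Reagents that add atoms: 2,4,6-triisopropylbenzenesulfonohydrazide, CC(C)c1cc(C(C)C)c(S(=O)(=O)NN)c(C(C)C)c1
Why: Condensation of the remaining ketone with the arenesulfonyl hydrazide gives the hydrazone needed for a Shapiro reaction, with the sulfonamide nitrogen anti to the quaternary carbon, and the dioxolane is stable in the absence of aqueous acid.

Step 5
Reactants: 8 methyl 5-chloro-5-oxopentanoate
Product: 9 methyl 5-[methoxy(methyl)amino]-5-oxopentanoate
Conditions: MeNHOMe·HCl, K2CO3, CH2Cl2/H2O, 0 °C → rt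
Reagents that add atoms: N,O-dimethylhydroxylamine hydrochloride, CNOC.Cl
Why: Schotten–Baumann acylation of the hydroxylamine by the acid chloride gives the Weinreb amide and leaves the methyl ester untouched.

Step 6
Reactants: 7 (E)-2,4,6-triisopropylbenzenesulfonyl hydrazone of ketone 6; 9 methyl 5-[methoxy(methyl)amino]-5-oxopentanoate
Product: 11 methyl 5-{(5R,6S)-5,6-dimethyl-6-[2-(2-methyl-1,3-dioxolan-2-yl)ethyl]cyclohex-1-en-1-yl}-5-oxopentanoate, via vinyllithium 10 (not isolated)
Conditions: n-BuLi (2.1 equiv), THF, −78 → 0 °C; then 9, −78 °C; H2O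
Reagents that add atoms: none
Why: Shapiro reaction in which double deprotonation (N–H, then the only α-CH2, C5) and loss of sulfinate and N2 give the C10 vinyllithium regiospecifically, which the Weinreb amide should acylate through its chelated tetrahedral intermediate (no over-addition) faster than the α-branch-free but less electrophilic methyl ester reacts.

Step 7
Reactants: 11 methyl 5-{(5R,6S)-5,6-dimethyl-6-[2-(2-methyl-1,3-dioxolan-2-yl)ethyl]cyclohex-1-en-1-yl}-5-oxopentanoate
Product: 13 (6R)-6-{(5R,6S)-5,6-dimethyl-6-[2-(2-methyl-1,3-dioxolan-2-yl)ethyl]cyclohex-1-en-1-yl}oxan-2-one, via hydroxy ester 12 (not isolated)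
Conditions: (S)-1-methyl-3,3-diphenyltetrahydro-1H,3H-pyrrolo[1,2-c][1,3,2]oxazaborole (cat.), BH3·SMe2, THF, −30 °C; aqueous work-up; then PPTS (cat.), PhMe, 60 °C
Reagents that add atoms: none
Why: Corey–Bakshi–Shibata reduction in which the (S)-oxazaborolidine treats the bulky cyclohexenyl group as the large substituent and should set C1 (R) under catalyst control, after which the δ-hydroxy ester lactonises under mild acid that spares the dioxolane.

Step 8
Reactants: 13 (6R)-6-{(5R,6S)-5,6-dimethyl-6-[2-(2-methyl-1,3-dioxolan-2-yl)ethyl]cyclohex-1-en-1-yl}oxan-2-one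
Product: 14 (6R)-3-methyl-6-{(5R,6S)-5,6-dimethyl-6-[2-(2-methyl-1,3-dioxolan-2-yl)ethyl]cyclohex-1-en-1-yl}oxan-2-one (mixture of C3 epimers)
Conditions: LiN(i-Pr)2, THF, −78 °C; MeI, −78 → −40 °C
Reagents that add atoms: iodomethane, CI
Why: Alkylation of the lactone lithium enolate installs the future C4 methyl, and the configuration of this centre does not matter because it is erased by enolisation in the next step.

Step 9
Reactants: 14 (6R)-3-methyl-6-{(5R,6S)-5,6-dimethyl-6-[2-(2-methyl-1,3-dioxolan-2-yl)ethyl]cyclohex-1-en-1-yl}oxan-2-one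
Product: 17 (4S,5R,8R,9S)-13-oxo-14,15-dinorhalim-1(10)-en-18-oic acid, via silyl ketene acetal 15 (not isolated), via silyl ester 16 (not isolated)
Conditions: LiN(i-Pr)2, TMSCl/Et3N, THF, −78 °C; then PhMe, 110 °C; then 1 M HCl, THF, rt
Reagents that add atoms: water, O
Why: Ireland–Claisen rearrangement of a lactone silyl ketene acetal, in which the ring enforces a boat transition state and C4 adds to C5 suprafacially to the departing C1–O bond, so that C1 (R) is relayed to C5 (attack anti to the pseudoaxial C9 methyl) and the fixed enol ether geometry places CO2H cis to C6 at the new quaternary C4 while ring A closes with the 1(10) olefin; aqueous HCl then cleaves the silyl ester and the dioxolane.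

Step 10
Reactants: 17 (4S,5R,8R,9S)-13-oxo-14,15-dinorhalim-1(10)-en-18-oic acid
Product: 18 methyl (4S,5R,8R,9S)-13-oxo-14,15-dinorhalim-1(10)-en-18-oate
Conditions: MeI, K2CO3, DMF, rt
Reagents that add atoms: iodomethane, CI
Why: SN2 O-alkylation of the carboxylate esterifies the hindered C4 acid without needing attack at its carbonyl, and the base is too weak to alkylate the methyl ketone.

Step 11
Reactants: 18 methyl (4S,5R,8R,9S)-13-oxo-14,15-dinorhalim-1(10)-en-18-oate; 19 ethyl 2-(diisopropoxyphosphoryl)acetate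
Product: 20 15-ethyl 18-methyl (4S,5R,8R,9S,13E)-halima-1(10),13-diene-15,18-dioate
Conditions: NaH, THF, 0 → 50 °C
Reagents that add atoms: none
Why: Horner–Wadsworth–Emmons olefination, in which the sodium phosphonoacetate carbanion adds reversibly to the C13 methyl ketone and the oxaphosphetane collapses by syn-elimination of phosphate to give the C13=C14 bond, so that the C14–C15 unit is joined to the bicyclic core in one operation. The closest known reaction type is the HWE olefination of aliphatic methyl ketones (the geranylacetone-to-farnesoate type). No ring is closed and no stereocentre is formed, but the 13E geometry made here is the information from which C13 and C14 are later derived (epoxidation on one face, then inversion at C13). The step needs E selectivity and chemoselectivity: the reversible addition and the bulky diisopropyl phosphonate should favour the isomer with the ester trans to the C12 chain, which is larger than the C16 methyl, and the minor Z isomer is to be removed by chromatography. The C4 methyl ester, on a quaternary carbon and non-enolisable, and the hindered trisubstituted 1(10) olefin should not be touched.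

Step 12
Reactants: 20 15-ethyl 18-methyl (4S,5R,8R,9S,13E)-halima-1(10),13-diene-15,18-dioate
Product: 21 methyl (4S,5R,8R,9S,13E)-15-hydroxyhalima-1(10),13-dien-18-oate
Conditions: i-Bu2AlH (2.2 equiv), CH2Cl2, −78 °C; aq. potassium sodium tartrate
Reagents that add atoms: none
Why: 1,2-Reduction of the unhindered conjugated ethyl ester by i-Bu2AlH at low temperature gives the allylic alcohol, while the neopentyl-type C4 methyl ester should react far more slowly.

Step 13
Reactants: 21 methyl (4S,5R,8R,9S,13E)-15-hydroxyhalima-1(10),13-dien-18-oate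
Product: 22 methyl (4S,5R,8R,9S,13S,14S)-13,14-epoxy-15-hydroxyhalim-1(10)-en-18-oate
Conditions: Ti(OiPr)4 (cat.), L-(+)-diethyl tartrate (cat.), t-BuOOH, 4 Å molecular sieves, CH2Cl2, −20 °C
Reagents that add atoms: tert-butyl hydroperoxide, CC(C)(C)OO
Why: Sharpless asymmetric epoxidation, in which the allylic hydroxyl binds the titanium tartrate so that only the 13,14-olefin is oxidised (the 1(10) olefin has no directing group), and L-(+)-tartrate should deliver oxygen to the face that gives the (13S,14S)-epoxide, as it does for geraniol.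

Step 14
Reactants: 22 methyl (4S,5R,8R,9S,13S,14S)-13,14-epoxy-15-hydroxyhalim-1(10)-en-18-oate
Product: 23 methyl (4S,5R,8R,9S,13R,14S)-13,14,15-trihydroxyhalim-1(10)-en-18-oate
Conditions: HClO4 (cat.), THF/H2O, 0 °C
Reagents that add atoms: water, O
Why: Acid-catalysed epoxide hydrolysis, in which water should open the protonated trisubstituted epoxide at the tertiary C13 with inversion (borderline SN2), turning the (13S,14S)-epoxide into the (13R,14S)-triol with C14 untouched.

Step 15
Reactants: 23 methyl (4S,5R,8R,9S,13R,14S)-13,14,15-trihydroxyhalim-1(10)-en-18-oate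
Product: 24 methyl (4S,5R,8R,9S,13R,14S)-14,15-diacetoxy-13-hydroxyhalim-1(10)-en-18-oate
Conditions: Ac2O, pyridine, CH2Cl2, rt
Reagents that add atoms: acetic anhydride, CC(=O)OC(C)=O
Why: Acylation with Ac2O/pyridine esterifies the primary C15 and secondary C14 hydroxyls, whereas the tertiary C13 hydroxyl should not react without a stronger acyl-transfer catalyst.

**Compound list**

1 | 2-methylcyclohex-2-en-1-one | CC1=CCCCC1=O | starting material
2 | dimethylaluminium (R)-2,3-dimethylcyclohex-1-en-1-olate (not isolated) | CC1=C(O[Al](C)C)CCC[C@H]1C | intermediate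
3 | (R)-[(2,3-dimethylcyclohex-1-en-1-yl)oxy]trimethylsilane | CC1=C(O[Si](C)(C)C)CCC[C@H]1C | intermediate
4 | methyl vinyl ketone (but-3-en-2-one) | CC(=O)C=C | starting material
5 | (2S,3R)-2,3-dimethyl-2-(3-oxobutyl)cyclohexan-1-one | O=C1CCC[C@@H](C)[C@]1(C)CCC(C)=O | intermediate
6 | (2S,3R)-2,3-dimethyl-2-[2-(2-methyl-1,3-dioxolan-2-yl)ethyl]cyclohexan-1-one | O=C1CCC[C@@H](C)[C@]1(C)CCC2(C)OCCO2 | intermediate
7 | (E)-2,4,6-triisopropylbenzenesulfonyl hydrazone of ketone 6 | CC(C)c1cc(C(C)C)c(S(=O)(=O)N/N=C2\CCC[C@@H](C)[C@]2(C)CCC3(C)OCCO3)c(C(C)C)c1 | intermediate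
8 | methyl 5-chloro-5-oxopentanoate | COC(=O)CCCC(Cl)=O | starting material
9 | methyl 5-[methoxy(methyl)amino]-5-oxopentanoate | COC(=O)CCCC(=O)N(C)OC | intermediate
10 | {(5R,6S)-5,6-dimethyl-6-[2-(2-methyl-1,3-dioxolan-2-yl)ethyl]cyclohex-1-en-1-yl}lithium (not isolated) | [Li]C1=CCC[C@@H](C)[C@]1(C)CCC2(C)OCCO2 | intermediate
11 | methyl 5-{(5R,6S)-5,6-dimethyl-6-[2-(2-methyl-1,3-dioxolan-2-yl)ethyl]cyclohex-1-en-1-yl}-5-oxopentanoate | COC(=O)CCCC(=O)C1=CCC[C@@H](C)[C@]1(C)CCC2(C)OCCO2 | intermediate
12 | methyl (5R)-5-hydroxy-5-{(5R,6S)-5,6-dimethyl-6-[2-(2-methyl-1,3-dioxolan-2-yl)ethyl]cyclohex-1-en-1-yl}pentanoate (not isolated) | COC(=O)CCC[C@@H](O)C1=CCC[C@@H](C)[C@]1(C)CCC2(C)OCCO2 | intermediate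
13 | (6R)-6-{(5R,6S)-5,6-dimethyl-6-[2-(2-methyl-1,3-dioxolan-2-yl)ethyl]cyclohex-1-en-1-yl}oxan-2-one | O=C1CCC[C@@H](O1)C2=CCC[C@@H](C)[C@]2(C)CCC3(C)OCCO3 | intermediate
14 | (6R)-3-methyl-6-{(5R,6S)-5,6-dimethyl-6-[2-(2-methyl-1,3-dioxolan-2-yl)ethyl]cyclohex-1-en-1-yl}oxan-2-one (C3 epimers) | CC1CC[C@@H](OC1=O)C2=CCC[C@@H](C)[C@]2(C)CCC3(C)OCCO3 | intermediate
15 | (2R)-5-methyl-6-(trimethylsilyloxy)-2-{(5R,6S)-5,6-dimethyl-6-[2-(2-methyl-1,3-dioxolan-2-yl)ethyl]cyclohex-1-en-1-yl}-3,4-dihydro-2H-pyran (not isolated) | CC1=C(O[Si](C)(C)C)O[C@H](CC1)C2=CCC[C@@H](C)[C@]2(C)CCC3(C)OCCO3 | intermediate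
16 | trimethylsilyl (4S,5R,8R,9S)-13,13-(ethylenedioxy)-14,15-dinorhalim-1(10)-en-18-oate (not isolated) | C[Si](C)(C)OC(=O)[C@@]1(C)CCC=C2[C@H]1CC[C@@H](C)[C@]2(C)CCC3(C)OCCO3 | intermediate
17 | (4S,5R,8R,9S)-13-oxo-14,15-dinorhalim-1(10)-en-18-oic acid | OC(=O)[C@@]1(C)CCC=C2[C@H]1CC[C@@H](C)[C@]2(C)CCC(C)=O | intermediate
18 | methyl (4S,5R,8R,9S)-13-oxo-14,15-dinorhalim-1(10)-en-18-oate | COC(=O)[C@@]1(C)CCC=C2[C@H]1CC[C@@H](C)[C@]2(C)CCC(C)=O | intermediate
19 | ethyl 2-(diisopropoxyphosphoryl)acetate | CCOC(=O)CP(=O)(OC(C)C)OC(C)C | starting material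
20 | 15-ethyl 18-methyl (4S,5R,8R,9S,13E)-halima-1(10),13-diene-15,18-dioate | COC(=O)[C@@]1(C)CCC=C2[C@H]1CC[C@@H](C)[C@]2(C)CC/C(C)=C/C(=O)OCC | intermediate
21 | methyl (4S,5R,8R,9S,13E)-15-hydroxyhalima-1(10),13-dien-18-oate | COC(=O)[C@@]1(C)CCC=C2[C@H]1CC[C@@H](C)[C@]2(C)CC/C(C)=C/CO | intermediate
22 | methyl (4S,5R,8R,9S,13S,14S)-13,14-epoxy-15-hydroxyhalim-1(10)-en-18-oate | COC(=O)[C@@]1(C)CCC=C2[C@H]1CC[C@@H](C)[C@]2(C)CC[C@]3(C)O[C@H]3CO | intermediate
23 | methyl (4S,5R,8R,9S,13R,14S)-13,14,15-trihydroxyhalim-1(10)-en-18-oate | COC(=O)[C@@]1(C)CCC=C2[C@H]1CC[C@@H](C)[C@]2(C)CC[C@@](C)(O)[C@H](CO)O | intermediate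
24 | methyl (4S,5R,8R,9S,13R,14S)-14,15-diacetoxy-13-hydroxyhalim-1(10)-en-18-oate | COC(=O)[C@@]1(C)CCC=C2[C@H]1CC[C@@H](C)[C@]2(C)CC[C@@](C)(O)[C@H](COC(C)=O)OC(C)=O | target

**Step count and risks**

Total steps: 15. Longest linear sequence: 14 (steps 1–4 and 6–15; step 5 is a one-step branch).

Step 9. What may go wrong: the [3,3] shift must pass through a strained boat and form a quaternary centre next to a ring carbon, so fragmentation or C-silylation of the fully substituted ketene acetal may outrun rearrangement, and facial control may erode at the temperature needed. The fallback sets out from 13 and comes back at 18; it builds the quaternary centre by enolate alkylation after a less congested rearrangement. Lactone 13 is enolised and silylated (LiN(i-Pr)2, TMSCl/Et3N) to the unmethylated silyl ketene acetal F1, which should rearrange more readily in hot toluene through the same boat to the silyl ester F2. Mild hydrolysis (K2CO3, MeOH/H2O, then pH 5) keeps the dioxolane and gives the C4–H acid F3, and MeI/K2CO3 gives the methyl ester F4. Deprotonation with LiN(i-Pr)2 and methylation with MeI on the enolate face anti to the C5–C6 bond of ring B should give the C4-methylated ester ketal F5, and 1 M HCl in THF removes the dioxolane to give 18.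

Step 11. What may go wrong: addition of the phosphonate anion to the unactivated ketone may be slow, and the methyl group and the C12 chain may be too alike for good E control, so that much material is lost as the Z isomer. The fallback sets out from 18 and comes back at 21; it replaces the olefination by a stereospecific syn-carbometalation. The kinetic enolate of the methyl ketone (LiN(i-Pr)2, −78 °C) is trapped with ClP(O)(OEt)2 to give the enol phosphate F6, and further LiN(i-Pr)2 eliminates phosphate to give the terminal alkyne F7. Zirconium-catalysed methylalumination (Me3Al, Cp2ZrCl2, CH2Cl2) adds methyl and aluminium syn across the triple bond, and trapping of the alkenylalane (as its n-BuLi ate complex) with paraformaldehyde should give the 13E allylic alcohol 21 as a single geometric isomer.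

Step 14. What may go wrong: ionisation at tertiary C13 may cause loss of stereospecificity (attack with retention), a 1,2-hydride shift to a carbonyl compound, or capture of the cation by the 1(10) olefin. The fallback sets out from 21 and comes back at 23; it never breaks a bond at C13. Epoxidation of 21 with D-(−)-diethyl tartrate in place of the L-ester gives the (13R,14R)-epoxy alcohol F8. Aqueous NaOH in t-BuOH induces a Payne rearrangement (the C15 alkoxide attacks C14 with inversion) to the 14,15-epoxy-13-ol F9, which hydroxide opens at the primary C15 to give the same (13R,14S)-triol 23; the hindered C4 methyl ester should survive.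

**Further compounds**

F1 | step 9 | (2R)-6-(trimethylsilyloxy)-2-{(5R,6S)-5,6-dimethyl-6-[2-(2-methyl-1,3-dioxolan-2-yl)ethyl]cyclohex-1-en-1-yl}-3,4-dihydro-2H-pyran | C[Si](C)(C)OC1=CCC[C@@H](O1)C2=CCC[C@@H](C)[C@]2(C)CCC3(C)OCCO3
F2 | step 9 | trimethylsilyl ester of the 4-demethyl acid (4-H on the face of H-5, dioxolane retained) | C[Si](C)(C)OC(=O)[C@H]1CCC=C2[C@H]1CC[C@@H](C)[C@]2(C)CCC3(C)OCCO3
F3 | step 9 | 4-demethyl-13,13-(ethylenedioxy)-14,15-dinorhalim-1(10)-en-18-oic acid (4-H on the face of H-5) | OC(=O)[C@H]1CCC=C2[C@H]1CC[C@@H](C)[C@]2(C)CCC3(C)OCCO3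
F4 | step 9 | methyl ester of acid F3 | COC(=O)[C@H]1CCC=C2[C@H]1CC[C@@H](C)[C@]2(C)CCC3(C)OCCO3
F5 | step 9 | methyl (4S,5R,8R,9S)-13,13-(ethylenedioxy)-14,15-dinorhalim-1(10)-en-18-oate | COC(=O)[C@@]1(C)CCC=C2[C@H]1CC[C@@H](C)[C@]2(C)CCC3(C)OCCO3
F6 | step 11 | diethyl enol phosphate of the methyl ketone of 18 (C13=CH2) | COC(=O)[C@@]1(C)CCC=C2[C@H]1CC[C@@H](C)[C@]2(C)CCC(=C)OP(=O)(OCC)OCC
F7 | step 11 | terminal alkyne from 18 (C12–C≡CH) | COC(=O)[C@@]1(C)CCC=C2[C@H]1CC[C@@H](C)[C@]2(C)CCC#C
F8 | step 14 | methyl (4S,5R,8R,9S,13R,14R)-13,14-epoxy-15-hydroxyhalim-1(10)-en-18-oate | COC(=O)[C@@]1(C)CCC=C2[C@H]1CC[C@@H](C)[C@]2(C)CC[C@@]3(C)O[C@@H]3CO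
F9 | step 14 | methyl (4S,5R,8R,9S,13R,14S)-14,15-epoxy-13-hydroxyhalim-1(10)-en-18-oate | COC(=O)[C@@]1(C)CCC=C2[C@H]1CC[C@@H](C)[C@]2(C)CC[C@@](C)(O)[C@@H]3CO3
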